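**Assumptions.** (i) Claisen rearrangement of 4-allyloxy-2-hydroxyacetophenone goes mainly to C3, the position between the two oxygens. (ii) The (S,S)-series of the chiral acid catalyst delivers the (2S) face. If it gives the opposite enantiomer, the (R,R) catalyst is used.

## Retrosynthesis
- Sophoranone is the 7-hydroxy-8-prenyl flavanone bearing a 4'-hydroxy-3',5'-diprenylphenyl group at C2. The three prenyls are disconnected to three allyls, to be converted by cross-metathesis with 2-methyl-2-butene last. Allyl groups survive the acidic key step, whereas prenyl groups would cyclize to chromans.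
- The C2 stereocentre and the C2–aryl bond come from one step: an enantioselective para-C–H Friedel–Crafts conjugate arylation of an 8-allyl-7-silyloxychromone with commercial 2,6-diallylphenol.
- The chromone is built from resacetophenone by 4-O-allylation, Claisen rearrangement to C3, then enaminone formation and cyclization. The rings form in this order: chromone pyranone ring, then the flavanone C2–aryl bond (with stereocentre), with the B ring arriving already intact.

## Route

**Step 1**
Reactants: 1 (2',4'-dihydroxyacetophenone), 2 (allyl bromide)
Product: 3 (1-(4-allyloxy-2-hydroxyphenyl)ethanone)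
Conditions: K2CO3, KI (cat.), acetone, reflux
Reagents that add atoms: allyl bromide, C=CCBr
Why: The 2-OH is chelated to the C=O, so only the 4-OH is alkylated (Williamson ether synthesis).

**Step 2**
Reactants: 3
Product: 4 (1-(3-allyl-2,4-dihydroxyphenyl)ethanone)
Conditions: N,N-diethylaniline, 200 °C, sealed tube, 2 h
Reagents that add atoms: none
Why: An aromatic Claisen [3,3] rearrangement moves the allyl group to the ortho position between the two oxygens. This C3 regiochemistry is the major outcome, and the minor 5-allyl isomer is removed by chromatography.

**Step 3**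
Reactants: 4, 5 (N,N-dimethylformamide dimethyl acetal)
Product: 6 ((E)-3-(dimethylamino)-1-(3-allyl-2,4-dihydroxyphenyl)prop-2-en-1-one)
Conditions: DMF-DMA (2 equiv), toluene, 90 °C
Reagents that add atoms: DMF-DMA, CN(C)C(OC)OC (adds =CH–NMe2)
Why: Acetyl-methyl condensation with the formamide acetal gives the enaminone (a Bredereck-type condensation).

**Step 4**
Reactants: 6
Product: 7 (8-allyl-7-hydroxychromone)
Conditions: 3 M HCl, EtOH, 70 °C
Reagents that add atoms: none
Why: Acid-mediated conjugate addition of the 2-OH to the enaminone, then loss of HNMe2, closes the pyranone ring.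

**Step 5**
Reactants: 7, 8 (TBSCl)
Product: 9 (8-allyl-7-(tert-butyldimethylsilyloxy)chromone)
Conditions: TBSCl, imidazole, DMF, rt
Reagents that add atoms: TBSCl, CC(C)(C)[Si](C)(C)Cl
Why: Silyl protection of the phenol removes its vinylogous-acid donation, so the chromone is more electrophilic. The TBS group is stable to the mild acid of step 6 and is removed under buffered, non-racemizing conditions in step 8.

**Step 6**
Reactants: 9, 10 (2,6-diallylphenol, commercial)
Product: 11 ((S)-8-allyl-2-(3,5-diallyl-4-hydroxyphenyl)-7-TBSO-chroman-4-one)
Conditions: (S,S)-IDPi Brønsted acid (5 mol %), toluene, 4 Å MS, 40 °C, 72 h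
Reagents that add atoms: none (the catalyst is not incorporated)
Why: Proposed new method: the chiral acid protonates the chromone C=O to give a 4-hydroxybenzopyrylium/IDPi anion ion pair. The open para C–H of the 2,6-disubstituted phenol attacks C2 within the chiral anion pocket, which sets the (2S) centre. Rearomatization then gives the 4-hydroxy-2H-chromene, which tautomerizes to the ketone at C3, a non-stereogenic carbon. The closest known reactions are chiral-acid-catalysed Friedel–Crafts conjugate additions of arenes to enones and para-alkylation of 2,6-disubstituted phenols, but a chromone as the electrophile and a phenol as the para-C–H nucleophile has not been shown. The two allyls block O- and ortho-attack, and the addition is atom-economical.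

**Step 7**
Reactants: 11, 12 (2-methyl-2-butene)
Product: 13 ((S)-8-prenyl-2-(4-hydroxy-3,5-diprenylphenyl)-7-TBSO-chroman-4-one)
Conditions: Hoveyda–Grubbs II (3 × 5 mol %, added in portions), 1,4-benzoquinone (20 mol %), 2-methyl-2-butene (neat, ~100 equiv), CH2Cl2, 40 °C, sealed tube
Reagents that add atoms: 2-methyl-2-butene, CC=C(C)C (supplies the =CMe2 terminus; propene is lost)
Why: Olefin cross-metathesis with the trisubstituted olefin converts each terminal allyl to prenyl. Benzoquinone suppresses Ru–H isomerization to propenyl. No stereocentre is touched.

**Step 8**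
Reactants: 13
Product: 14 (sophoranone)
Conditions: TBAF–AcOH (1:1), THF, 0 °C, 1 h
Reagents that add atoms: none
Why: Buffered fluoride removes the aryl TBS ether without opening the flavanone (no retro-oxa-Michael), so the C2 configuration is retained.

## Compound list
1 | 2',4'-dihydroxyacetophenone | CC(=O)c1ccc(O)cc1O | starting material
2 | allyl bromide | C=CCBr | starting material
3 | 1-(4-allyloxy-2-hydroxyphenyl)ethanone | CC(=O)c1ccc(OCC=C)cc1O | intermediate
4 | 1-(3-allyl-2,4-dihydroxyphenyl)ethanone | CC(=O)c1ccc(O)c(CC=C)c1O | intermediate
5 | N,N-dimethylformamide dimethyl acetal | CN(C)C(OC)OC | starting material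
6 | (E)-enaminone of 4 | CN(C)/C=C/C(=O)c1ccc(O)c(CC=C)c1O | intermediate
7 | 8-allyl-7-hydroxychromone | C=CCc1c(O)ccc2c(=O)ccoc12 | intermediate
8 | tert-butyldimethylsilyl chloride | CC(C)(C)[Si](C)(C)Cl | starting material
9 | 8-allyl-7-TBSO-chromone | C=CCc1c(O[Si](C)(C)C(C)(C)C)ccc2c(=O)ccoc12 | intermediate
10 | 2,6-diallylphenol | C=CCc1cccc(CC=C)c1O | starting material
11 | (S)-8-allyl-2-(3,5-diallyl-4-hydroxyphenyl)-7-TBSO-chroman-4-one | C=CCc1cc([C@@H]2CC(=O)c3ccc(O[Si](C)(C)C(C)(C)C)c(CC=C)c3O2)cc(CC=C)c1O | intermediate
12 | 2-methyl-2-butene | CC=C(C)C | starting material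
13 | (S)-7-TBSO-8-prenyl-2-(4-hydroxy-3,5-diprenylphenyl)chroman-4-one | CC(C)=CCc1cc([C@@H]2CC(=O)c3ccc(O[Si](C)(C)C(C)(C)C)c(CC=C(C)C)c3O2)cc(CC=C(C)C)c1O | intermediate
14 | sophoranone | CC(C)=CCc1cc([C@@H]2CC(=O)c3ccc(O)c(CC=C(C)C)c3O2)cc(CC=C(C)C)c1O | target

## Summary
Total steps: 8. Longest linear sequence: 8 (1 → 3 → 4 → 6 → 7 → 9 → 11 → 13 → 14).

**Three steps most likely to fail**
1. **Step 6 (proposed new step).** The chromone may be too weakly electrophilic, or the acid may racemize the product through ring-opening of the 4-hydroxybenzyl C–O bond to a quinone methide.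
   - Fallback (known chemistry): a different bond construction. Run a Claisen–Schmidt condensation of a protected 4 with 3,5-diallyl-4-hydroxybenzaldehyde to give the 2'-hydroxychalcone. Cyclize it with a cinchona-derived bifunctional thiourea oxa-Michael catalyst. Alternatively, carry out a Pd/pyridine-oxazoline asymmetric 1,4-arylation of chromone 9 with the 3,5-diallyl-4-protected-phenylboronic acid, then continue with steps 7–8.
2. **Step 7.** The triple cross-metathesis may stall at the mono- or di-prenyl stage, or alkene isomerization may give ArCH=CMe2 or propenyl side products.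
   - Fallback: convert each allyl to prenyl stepwise. Use OsO4/NaIO4 cleavage to the aryl-acetaldehyde, then Wittig olefination with Ph3P=CMe2 (salt-free, –78 °C, with the 4'-OH as a TIPS ether).
3. **Step 2.** Claisen regioselectivity may give too much of the 5-allyl isomer.
   - Fallback: use a directed-metalation route. C2-lithiate 1,3-bis(MOM-oxy)benzene and allylate it (CuI, allyl bromide). Remove the MOM groups, then acetylate regioselectively at C4 with AcOH/BF3·OEt2 to give 4 without a Claisen step.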